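**Strategy.** Ring A is disconnected across C4–C4a and C1–C8a. Both bonds are made in one intramolecular Diels–Alder reaction between an E-configured methyl 2-vinylbut-2-enoate unit (C1–C4) and the α-formyl trisubstituted alkene C4a=C8a. The step exploits the cis relation, on ring A, of the C8a methyl carbon and the C1 formyl carbon: in the precursor these two carbons are linked as C–SiMe2–O–C, a temporary six-membered siloxane ring that fixes the regiochemistry, holds the CH2O group on the inside of the diene and so delivers C1, C4a and C8a with the trans-decalin pattern. Ring B then closes by a chloride-terminated Prins reaction, and silicon is removed tracelessly.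

Key step: step 12

Numbering: octahydronaphthalene locants of the target are used throughout. Ring A = C1, C2, C3, C4, C4a, C8a; ring B = C4a, C5, C6, C7, C8, C8a. C11 = carbon on C1 (the CHO carbon), C12 = carboxyl carbon on C2, C13 = methyl carbon on C8a. β = face of C13, α = face of the C4a hydrogen.

Assumption: the sodium dienolate 5 carries the α-methyl cis to O–Na (it derives from the s-trans acyl imide), so that the (4S)-auxiliary gives the R quaternary centre.

Assumption: the (S)-oxazaborolidinium catalyst opens the face of C8a from which CHO → C4a → C13H2 runs clockwise, as it does for 2-substituted acroleins.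

Step 1
Reactants: 1 (4S)-4-benzyl-1,3-oxazolidin-2-one; 2 (2E)-2-methylbut-2-enoyl chloride
Product: 4 (4S)-4-benzyl-3-[(2E)-2-methylbut-2-enoyl]-1,3-oxazolidin-2-one, via lithium oxazolidinide 3 (not isolated)
Conditions: n-BuLi, THF, −78 °C; then 2, −78 to 0 °C
Reagents that add atoms: none
Why: N-acylation of the lithiated oxazolidinone by the acid chloride attaches the chiral auxiliary; no stereocentre is formed.

Step 2
Reactants: 4 (4S)-4-benzyl-3-[(2E)-2-methylbut-2-enoyl]-1,3-oxazolidin-2-one
Product: 6 (4S)-4-benzyl-3-[(2R)-2-ethenyl-2-methylpent-4-enoyl]-1,3-oxazolidin-2-one, via sodium dienolate 5 (not isolated)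
Conditions: NaHMDS, THF, −78 °C; allyl iodide, −78 to −30 °C
Reagents that add atoms: allyl iodide, C=CCI
Why: Deprotonation at the γ-methyl gives the chelated sodium dienolate, which is alkylated at the α-carbon on the face opposite the benzyl group (auxiliary-controlled deconjugative α-alkylation of an N-enoyl oxazolidinone), setting the quaternary centre, the future C5, as R.

Step 3
Reactants: 6 (4S)-4-benzyl-3-[(2R)-2-ethenyl-2-methylpent-4-enoyl]-1,3-oxazolidin-2-one
Product: 7 (2R)-2-ethenyl-2-methylpent-4-en-1-ol
Conditions: LiBH4, H2O (1 equiv), Et2O, 0 °C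
Reagents that add atoms: none
Why: LiBH4 cleaves the N-acyl bond reductively (standard removal of the oxazolidinone auxiliary) and leaves the quaternary centre and both alkenes untouched.

Step 4
Reactants: 7 (2R)-2-ethenyl-2-methylpent-4-en-1-ol
Product: 8 (2R)-2-ethenyl-2-methylpent-4-enal
Conditions: Dess–Martin periodinane, CH2Cl2, 0 °C to rt
Reagents that add atoms: none
Why: Dess–Martin oxidation of the primary alcohol gives the aldehyde, which has no α-hydrogen and therefore cannot racemise.

Step 5
Reactants: 8 (2R)-2-ethenyl-2-methylpent-4-enal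
Product: 9 methyl (2Z,4R)-4-ethenyl-2-iodo-4-methylhepta-2,6-dienoate
Conditions: Ph3P=CHCO2Me, N-iodosuccinimide, CH2Cl2, −20 °C; then 8, toluene, 60 °C
Reagents that add atoms: methyl (triphenylphosphoranylidene)acetate, COC(=O)C=P(c1ccccc1)(c1ccccc1)c1ccccc1; N-iodosuccinimide, O=C1CCC(=O)N1I
Why: Wittig olefination with the α-iodo stabilised ylide formed in the flask should give the Z α-iodo enoate (ester trans to the quaternary carbon), so iodine marks the future C8a on the side of C5.

Step 6
Reactants: 9 methyl (2Z,4R)-4-ethenyl-2-iodo-4-methylhepta-2,6-dienoate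
Product: 10 (2Z,4R)-4-ethenyl-2-iodo-4-methylhepta-2,6-dien-1-ol
Conditions: DIBAL-H, CH2Cl2, −78 °C
Reagents that add atoms: none
Why: DIBAL-H reduces the ester to the allylic alcohol by 1,2-hydride addition without touching the vinyl iodide or the alkene geometry.

Step 7
Reactants: 10 (2Z,4R)-4-ethenyl-2-iodo-4-methylhepta-2,6-dien-1-ol
Product: 11 (2Z,4R)-4-ethenyl-2-iodo-4-methylhepta-2,6-dienal
Conditions: Dess–Martin periodinane, CH2Cl2, 0 °C to rt
Reagents that add atoms: none
Why: Dess–Martin oxidation of the allylic alcohol gives the α-iodo enal with the formyl group (future C8) trans to C5.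

Step 8
Reactants: 12 glycolaldehyde dimer (1,4-dioxane-2,5-diol)
Product: 13 methyl (2Z)-4-hydroxy-2-iodobut-2-enoate
Conditions: Ph3P=CHCO2Me, N-iodosuccinimide, CH2Cl2, −20 °C; then 12, 40 °C
Reagents that add atoms: methyl (triphenylphosphoranylidene)acetate, COC(=O)C=P(c1ccccc1)(c1ccccc1)c1ccccc1; N-iodosuccinimide, O=C1CCC(=O)N1I
Why: Wittig olefination of glycolaldehyde, released from its dimer, with the same α-iodo ylide gives the Z iodide in which CH2OH is trans to the ester and therefore cannot lactonise.

Step 9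
Reactants: 13 methyl (2Z)-4-hydroxy-2-iodobut-2-enoate
Product: 14 methyl (2E)-2-ethenyl-4-hydroxybut-2-enoate
Conditions: tributyl(vinyl)stannane, Pd(PPh3)4 (5 mol %), CuI (10 mol %), DMF, rt
Reagents that add atoms: tributyl(vinyl)stannane, C=C[Sn](CCCC)(CCCC)CCCC
Why: Stille coupling replaces iodine by vinyl with retention of the alkene geometry, which places CH2OH cis to the new vinyl group, i.e. on the inside of the diene.

Step 10
Reactants: 14 methyl (2E)-2-ethenyl-4-hydroxybut-2-enoate
Product: 15 methyl (2E)-4-{[(bromomethyl)dimethylsilyl]oxy}-2-ethenylbut-2-enoate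
Conditions: BrCH2SiMe2Cl, Et3N, DMAP (cat.), CH2Cl2, 0 °C
Reagents that add atoms: (bromomethyl)chlorodimethylsilane, C[Si](C)(Cl)CBr
Why: Silylation of the primary alcohol with the (bromomethyl)dimethylsilyl chloride installs the silicon atom and the CH2 carbon (the future C8a methyl, C13) of the tether.

Step 11
Reactants: 15 methyl (2E)-4-{[(bromomethyl)dimethylsilyl]oxy}-2-ethenylbut-2-enoate; 11 (2Z,4R)-4-ethenyl-2-iodo-4-methylhepta-2,6-dienal
Product: 17 methyl (2E)-2-ethenyl-4-({[(2Z,4R)-4-ethenyl-2-formyl-4-methylhepta-2,6-dien-1-yl]dimethylsilyl}oxy)but-2-enoate, via organozinc bromide 16 (not isolated)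
Conditions: Zn dust (activated with 1,2-dibromoethane and TMSCl), LiCl, THF, 45 °C; then 11, Pd(OAc)2 (3 mol %), SPhos (6 mol %), THF, 0 °C to rt
Reagents that add atoms: none
Why: Zinc insertion into the α-silyl C–Br bond followed by Negishi cross-coupling with the vinyl iodide, with retention of its geometry, forms the C13–C8a bond and so places the tether carbon cis to C5 and the formyl group trans to it.

Step 12
Reactants: 17 methyl (2E)-2-ethenyl-4-({[(2Z,4R)-4-ethenyl-2-formyl-4-methylhepta-2,6-dien-1-yl]dimethylsilyl}oxy)but-2-enoate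
Product: 18 siloxane-bridged cycloadduct (ring A cyclohexene with C2=C3 and CO2Me on C2; C8a carries CHO and β-C13H2; C1 carries β-C11H2; C13–SiMe2–O–C11 ring cis-fused; C4a carries α-H and the R quaternary C5 with methyl, allyl and vinyl)
Conditions: (S)-B-(o-tolyl)oxazaborolidine from (S)-α,α-diphenylprolinol, activated with Tf2NH (20 mol %), CH2Cl2, −40 to −20 °C
Reagents that add atoms: none
Why: Type 1 intramolecular Diels–Alder reaction of an α-tethered 2-substituted acrolein under a cationic oxazaborolidine (closest known types: intramolecular Diels–Alder reactions of Z-dienes to cis-fused bicycles, silicon-tethered cycloadditions, oxazaborolidinium catalysis of 2-substituted enals), in which the activated alkene C4a=C8a adds across C1 and C4 of the diene in a concerted, asynchronous [4+2] process. Ring A is closed as a six-membered ring by the cycloaddition, and the temporary siloxane ring (C1–C11–O–Si–C13–C8a) is closed at the same time as a cis-fused six-membered ring because the tether starts from the inside position of the Z-diene. At C4a and C8a the alkene geometry is transferred suprafacially, so C13 and C5 stay cis and the formyl group (future C8) is trans to C5, which is the trans-decalin relationship. At C1 the inside CH2O group must end cis to the tethered C13, i.e. β like the future C8a methyl, with the formyl group endo and the bulky C5 group exo. The face of the alkene relative to the existing C5 centre is not secured by the substrate and is imposed by the (S)-catalyst. The regiochemistry, which the ester-substituted diene alone would not give, is fixed by the four-atom tether.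

Step 13
Reactants: 18 siloxane-bridged cycloadduct
Product: 19 siloxane-bridged chlorohydrin (trans-decalin with 6β-Cl, 8α-OH, 5β-methyl, 5α-allyl, CO2Me on C2, C2=C3; C13H2 on C8a and C11H2 on C1 bridged as C13–SiMe2–O–C11)
Conditions: SnCl4, CH2Cl2, −78 °C; aq NaHCO3
Reagents that add atoms: tin tetrachloride, Cl[Sn](Cl)(Cl)Cl
Why: Chloride-terminated Prins (cation–olefin) cyclisation: the SnCl4-bound C8 aldehyde is attacked by the terminal carbon of the C5 vinyl group (6-endo closure, chair transition state) in preference to the allyl group that would give a seven-membered ring, the C8–O bond lies axial (α) to avoid the peri C11H2–O/siloxane ring, and chloride adds anti to the new C7–C8 bond to give the equatorial 6β-chloride, while the fixed C5 centre puts its methyl group β-axial.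

Step 14
Reactants: 19 siloxane-bridged chlorohydrin
Product: 21 allyl γ-lactone (C12(=O)–O–C11H2 ring across C2/C1; C8a methyl; 6β-Cl, 8α-OH, 5β-methyl, 5α-allyl), via hydroxy ester 20 (not isolated)
Conditions: Bu4NF, DMF, 70 °C
Reagents that add atoms: none
Why: Fluoride-induced protodesilylation of the 1-oxa-2-silacyclohexane (the known traceless cleavage of siloxanes derived from (bromomethyl)silyl ethers) turns C13–Si into the C8a methyl group and frees the C11 alkoxide, which closes onto the adjacent C2 ester to the γ-lactone; no stereocentre is affected.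

Step 15
Reactants: 21 allyl γ-lactone; 22 2-methylbut-3-en-2-ol
Product: 23 side-chain γ-lactone (as 21, with the 5α-[(2E)-4-hydroxy-4-methylpent-2-en-1-yl] chain)
Conditions: 22 (10 equiv), second-generation Grubbs catalyst (5 mol %), CH2Cl2, 40 °C
Reagents that add atoms: none
Why: Olefin cross-metathesis of the terminal allyl group with the tertiary allylic alcohol should give the E alkene under thermodynamic control, the conjugated trisubstituted ring alkene being unreactive.

Step 16
Reactants: 23 side-chain γ-lactone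
Product: 25 methyl (1R,4aR,5S,6S,8S,8aS)-6-chloro-8-hydroxy-1-(hydroxymethyl)-5-[(2E)-4-hydroxy-4-methylpent-2-en-1-yl]-5,8a-dimethyl-1,4,4a,5,6,7,8,8a-octahydronaphthalene-2-carboxylate, via lithium carboxylate 24 (not isolated)
Conditions: LiOH (1.05 equiv), THF/H2O, 0 °C to rt; evaporate; MeI, DMF, 0 °C; used at once
Reagents that add atoms: lithium hydroxide, [Li+].[OH-]; iodomethane, CI
Why: Hydroxide opens the lactone to the lithium carboxylate, and SN2 methylation of the carboxylate with iodomethane restores the methyl ester without a base strong enough to re-close the lactone or to disturb the chlorohydrin.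

Step 17
Reactants: 25 hydroxy ester triol
Product: 26 methyl (1R,4aR,5S,6S,8S,8aS)-6-chloro-1-formyl-8-hydroxy-5-[(2E)-4-hydroxy-4-methylpent-2-en-1-yl]-5,8a-dimethyl-1,4,4a,5,6,7,8,8a-octahydronaphthalene-2-carboxylate (target)
Conditions: TEMPO (10 mol %), PhI(OAc)2, CH2Cl2, rt
Reagents that add atoms: none
Why: TEMPO-catalysed oxidation with PhI(OAc)2 is selective for the primary alcohol over the hindered secondary and the tertiary alcohols and is not basic, so the epimerisable C1 centre keeps its β-formyl configuration.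

**Compound list**

1 | (4S)-4-benzyl-1,3-oxazolidin-2-one | O=C1N[C@@H](Cc2ccccc2)CO1 | starting material
2 | (2E)-2-methylbut-2-enoyl chloride | C/C=C(\C)C(=O)Cl | starting material
3 | lithium (4S)-4-benzyl-2-oxo-1,3-oxazolidin-3-ide | [Li+].O=C1[N-][C@@H](Cc2ccccc2)CO1 | intermediate
4 | (4S)-4-benzyl-3-[(2E)-2-methylbut-2-enoyl]-1,3-oxazolidin-2-one | C/C=C(\C)C(=O)N1[C@@H](Cc2ccccc2)COC1=O | intermediate
5 | sodium dienolate of 4 (O–Na cis to the α-methyl) | [Na+].[O-]/C(N1[C@@H](Cc2ccccc2)COC1=O)=C(\C)C=C | intermediate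
6 | (4S)-4-benzyl-3-[(2R)-2-ethenyl-2-methylpent-4-enoyl]-1,3-oxazolidin-2-one | O=C([C@](C)(CC=C)C=C)N1[C@@H](Cc2ccccc2)COC1=O | intermediate
7 | (2R)-2-ethenyl-2-methylpent-4-en-1-ol | OC[C@](C)(CC=C)C=C | intermediate
8 | (2R)-2-ethenyl-2-methylpent-4-enal | O=C[C@](C)(CC=C)C=C | intermediate
9 | methyl (2Z,4R)-4-ethenyl-2-iodo-4-methylhepta-2,6-dienoate | COC(=O)/C(I)=C/[C@](C)(CC=C)C=C | intermediate
10 | (2Z,4R)-4-ethenyl-2-iodo-4-methylhepta-2,6-dien-1-ol | OC/C(I)=C/[C@](C)(CC=C)C=C | intermediate
11 | (2Z,4R)-4-ethenyl-2-iodo-4-methylhepta-2,6-dienal | O=C/C(I)=C/[C@](C)(CC=C)C=C | intermediate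
12 | glycolaldehyde dimer (1,4-dioxane-2,5-diol) | OC1COC(O)CO1 | starting material
13 | methyl (2Z)-4-hydroxy-2-iodobut-2-enoate | COC(=O)/C(I)=C/CO | intermediate
14 | methyl (2E)-2-ethenyl-4-hydroxybut-2-enoate | COC(=O)/C(C=C)=C/CO | intermediate
15 | methyl (2E)-4-{[(bromomethyl)dimethylsilyl]oxy}-2-ethenylbut-2-enoate | COC(=O)/C(C=C)=C/CO[Si](C)(C)CBr | intermediate
16 | bromo[({[(2E)-3-(methoxycarbonyl)penta-2,4-dien-1-yl]oxy}dimethylsilyl)methyl]zinc | COC(=O)/C(C=C)=C/CO[Si](C)(C)C[Zn]Br | intermediate
17 | methyl (2E)-2-ethenyl-4-({[(2Z,4R)-4-ethenyl-2-formyl-4-methylhepta-2,6-dien-1-yl]dimethylsilyl}oxy)but-2-enoate | COC(=O)/C(C=C)=C/CO[Si](C)(C)C/C(C=O)=C\[C@](C)(CC=C)C=C | intermediate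
18 | siloxane-bridged cycloadduct: ring A cyclohexene (C2=C3, CO2Me on C2); C8a bears CHO and β-C13H2; C1 bears β-C11H2; C13–SiMe2–O–C11; C4a bears α-H and the R quaternary C5 (methyl, allyl, vinyl) | COC(=O)C1=CC[C@@H]([C@](C)(CC=C)C=C)[C@@](C=O)(C[Si](C)(C)O2)[C@H]1C2 | intermediate
19 | siloxane-bridged chlorohydrin: trans-decalin, 6β-Cl, 8α-OH, 5β-methyl, 5α-allyl, CO2Me on C2, C2=C3, C13–SiMe2–O–C11 bridge on the β face | COC(=O)C1=CC[C@H]2[C@](C)(CC=C)[C@@H](Cl)C[C@H](O)[C@]2(C[Si](C)(C)O3)[C@H]1C3 | intermediate
20 | methyl (1R,4aR,5S,6S,8S,8aS)-6-chloro-8-hydroxy-1-(hydroxymethyl)-5,8a-dimethyl-5-(prop-2-en-1-yl)-1,4,4a,5,6,7,8,8a-octahydronaphthalene-2-carboxylate | COC(=O)C1=CC[C@H]2[C@](C)(CC=C)[C@@H](Cl)C[C@H](O)[C@]2(C)[C@H]1CO | intermediate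
21 | allyl γ-lactone: lactone of 20 between C12 (on C2) and the C11 oxygen (on C1) | O=C1OC[C@H]2C1=CC[C@H]3[C@](C)(CC=C)[C@@H](Cl)C[C@H](O)[C@]23C | intermediate
22 | 2-methylbut-3-en-2-ol | C=CC(C)(C)O | starting material
23 | side-chain γ-lactone: as 21 with the 5α-[(2E)-4-hydroxy-4-methylpent-2-en-1-yl] group | O=C1OC[C@H]2C1=CC[C@H]3[C@](C)(C/C=C/C(C)(C)O)[C@@H](Cl)C[C@H](O)[C@]23C | intermediate
24 | lithium carboxylate of the opened lactone (C2–CO2Li, C1–CH2OH) | [Li+].[O-]C(=O)C1=CC[C@H]2[C@](C)(C/C=C/C(C)(C)O)[C@@H](Cl)C[C@H](O)[C@]2(C)[C@H]1CO | intermediate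
25 | methyl (1R,4aR,5S,6S,8S,8aS)-6-chloro-8-hydroxy-1-(hydroxymethyl)-5-[(2E)-4-hydroxy-4-methylpent-2-en-1-yl]-5,8a-dimethyl-1,4,4a,5,6,7,8,8a-octahydronaphthalene-2-carboxylate | COC(=O)C1=CC[C@H]2[C@](C)(C/C=C/C(C)(C)O)[C@@H](Cl)C[C@H](O)[C@]2(C)[C@H]1CO | intermediate
26 | methyl (1R,4aR,5S,6S,8S,8aS)-6-chloro-1-formyl-8-hydroxy-5-[(2E)-4-hydroxy-4-methylpent-2-en-1-yl]-5,8a-dimethyl-1,4,4a,5,6,7,8,8a-octahydronaphthalene-2-carboxylate | COC(=O)C1=CC[C@H]2[C@](C)(C/C=C/C(C)(C)O)[C@@H](Cl)C[C@H](O)[C@]2(C)[C@H]1C=O | target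

**Totals and risks**

Total step count: 17. Longest linear sequence: 14 steps (steps 1–7 and 11–17); the diene branch is steps 8–10.

Most likely to fail, in this order:

1. Step 12. The acidic catalyst may ionise or cleave the allylic Si–O linkage before the electron-poor Z-diene has reacted, and the catalyst may not fully override the weak facial bias of the C5 centre. The fallback sets out from 15 and returns at 21. The ester of 15 is reduced with DIBAL-H (CH2Cl2, −78 °C) to the allylic alcohol F1, which is protected (TBSCl, imidazole) as the silyl ether F2. Zinc insertion gives the organozinc bromide F3, and Negishi coupling with 11 gives the trienal F4, whose diene is now electron-rich and matched with the enal. Cycloaddition under the same oxazaborolidinium catalyst at −78 °C should give the cycloadduct F5, and SnCl4 should close ring B to the chlorohydrin F6. Bu4NF in DMF at 70 °C removes both silicon groups and gives the triol F7; with no ester present, no lactone forms at this point. MnO2 in CH2Cl2 then oxidises the allylic alcohol, and the lactol that follows, to the lactone 21.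

2. Step 13. The secondary C6 cation next to the quaternary C5 may undergo a 1,2-alkyl shift or lose a proton, the allyl group may compete, or the C8–O bond may settle equatorial. The fallback sets out from 18 and returns at 19. Pinnick oxidation (NaClO2, NaH2PO4, 2-methylbut-2-ene) gives the acid F8, and 1-chloro-N,N,2-trimethylprop-1-en-1-amine converts it into the acid chloride F9. SnCl4 (CH2Cl2, −78 °C) effects intramolecular acylation of the vinyl group with chloride capture to the β-chloro ketone F10, in which the chloride can reach the equatorial position by reversible elimination–addition. L-Selectride (THF, −78 °C) should attack the hindered ketone from the equatorial direction, as with 4,4-disubstituted 3-keto terpenoids, and give the axial alcohol 19.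

3. Step 14. Cleavage of the neopentyl C–Si bond may be incomplete, and hot fluoride may trigger Grob-type fragmentation of the 1,3-chlorohydrin or hydrolyse the ester. The fallback sets out from 19 and returns at 21. Tamao–Fleming oxidation (KF, KHCO3, H2O2, THF/MeOH; then PPTS) converts C–Si into C–OH and, after lactonisation, gives the hydroxymethyl lactone F11. The primary alcohol is converted selectively into the iodide F12 (PPh3, I2, imidazole, Appel reaction), and Bu3SnH/AIBN reduces the C–I bond to the methyl group of 21 while the secondary chloride survives.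

**Further compounds**

F1 | step 12 | (2E)-4-{[(bromomethyl)dimethylsilyl]oxy}-2-ethenylbut-2-en-1-ol | OC/C(C=C)=C/CO[Si](C)(C)CBr
F2 | step 12 | tert-butyldimethylsilyl ether of F1 | CC(C)(C)[Si](C)(C)OC/C(C=C)=C/CO[Si](C)(C)CBr
F3 | step 12 | organozinc bromide from F2 | CC(C)(C)[Si](C)(C)OC/C(C=C)=C/CO[Si](C)(C)C[Zn]Br
F4 | step 12 | trienal (as 17 with CH2OTBS in place of CO2Me) | CC(C)(C)[Si](C)(C)OC/C(C=C)=C/CO[Si](C)(C)C/C(C=O)=C\[C@](C)(CC=C)C=C
F5 | step 12 | cycloadduct (as 18 with CH2OTBS on C2) | CC(C)(C)[Si](C)(C)OCC1=CC[C@@H]([C@](C)(CC=C)C=C)[C@@](C=O)(C[Si](C)(C)O2)[C@H]1C2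
F6 | step 12 | chlorohydrin (as 19 with CH2OTBS on C2) | CC(C)(C)[Si](C)(C)OCC1=CC[C@H]2[C@](C)(CC=C)[C@@H](Cl)C[C@H](O)[C@]2(C[Si](C)(C)O3)[C@H]1C3
F7 | step 12 | triol (as 20 with CH2OH on C2) | OCC1=CC[C@H]2[C@](C)(CC=C)[C@@H](Cl)C[C@H](O)[C@]2(C)[C@H]1CO
F8 | step 13 | carboxylic acid (as 18 with CO2H on C8a) | COC(=O)C1=CC[C@@H]([C@](C)(CC=C)C=C)[C@@](C(=O)O)(C[Si](C)(C)O2)[C@H]1C2
F9 | step 13 | acid chloride of F8 | COC(=O)C1=CC[C@@H]([C@](C)(CC=C)C=C)[C@@](C(=O)Cl)(C[Si](C)(C)O2)[C@H]1C2
F10 | step 13 | β-chloro ketone (as 19 with C8=O) | COC(=O)C1=CC[C@H]2[C@](C)(CC=C)[C@@H](Cl)CC(=O)[C@]2(C[Si](C)(C)O3)[C@H]1C3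
F11 | step 14 | hydroxymethyl lactone (as 21 with CH2OH on C8a) | O=C1OC[C@H]2C1=CC[C@H]3[C@](C)(CC=C)[C@@H](Cl)C[C@H](O)[C@]23CO
F12 | step 14 | iodomethyl lactone (as 21 with CH2I on C8a) | O=C1OC[C@H]2C1=CC[C@H]3[C@](C)(CC=C)[C@@H](Cl)C[C@H](O)[C@]23CI
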